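## Retrosynthesis (overview)

1. Sargachromanol C comes from its phenol TBS ether by fluoride deprotection. The prenyl tail comes from cross-metathesis of a terminal alkene with 2-methyl-2-butene. That alkene comes from catalytic asymmetric allylboration of an (E)-α-methyl enal, which comes from a Wittig reaction of an aldehyde.
2. The aldehyde comes from DIBAL reduction of an ester. The ester comes from a Negishi coupling of the chroman alkyl bromide with an (E)-trisubstituted vinyl iodide (carboalumination/iodination of ethyl pent-4-ynoate).
3. The chroman alkyl bromide, with its C2 quaternary stereocenter, is made in one step by a proposed IDPi-catalysed [4+2] of an o-quinone methide with 4-bromo-2-methylbut-1-ene. The o-quinone methide comes from the TBS-protected salicyl alcohol, which is made from 2-methylhydroquinone (TBS protection, ortho-formylation, reduction).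
4. Ring order: the arene is present from the start, the pyran ring and C2 are formed in step 4, and the two E-alkenes and the carbinol are built afterwards.

Assumptions: (i) the absolute sense of the chiral catalysts (IDPi in step 4, BINOL in step 9) is chosen to give 2R and 9R, and is checked in a test run; (ii) mono-silylation in step 1 is selective for the less hindered 4-OH.

## Route

**Step 1**
Reactants: 1, 2-methylbenzene-1,4-diol (2-methylhydroquinone)
Product: 2, 4-(TBSO)-2-methylphenol
Conditions: TBSCl (1.0 equiv), imidazole, CH2Cl2, 0 °C; chromatographic separation from the regioisomer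
Reagents that add atoms: TBSCl, CC(C)(C)[Si](C)(C)Cl
Why: Silylation of the less hindered OH, which is para to the other OH and remote from the Me group, gives the 4-OTBS phenol. This protects the future C6-oxygen with a group that is removed under mild conditions at the end (silyl protection).

**Step 2**
Reactants: 2
Product: 3, 5-(TBSO)-2-hydroxy-3-methylbenzaldehyde
Conditions: MgCl2, Et3N, (CH2O)n, MeCN, reflux
Reagents that add atoms: paraformaldehyde (formaldehyde), C=O
Why: Magnesium-phenoxide-directed ortho-formylation (Hansen–Skattebøl) occurs only at C6, since the other ortho position carries Me and the para position carries OTBS.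

**Step 3**
Reactants: 3
Product: 4, [2-hydroxy-3-methyl-5-(TBSO)phenyl]methanol
Conditions: NaBH4, MeOH, 0 °C
Reagents that add atoms: none
Why: Simple aldehyde reduction gives the o-quinone methide precursor; the aryl silyl ether is untouched.

**Step 4**
Reactants: 4; 5, 4-bromo-2-methylbut-1-ene (CC(=C)CCBr, commercial)
Product: 6, tert-butyl{[(2S)-2-(2-bromoethyl)-2,8-dimethylchroman-6-yl]oxy}dimethylsilane. This is the same spatial arrangement as the target C2 (R); the CIP label changes because of Br.
Conditions: IDPi (5 mol %; the antipode that gives (2S)-6), toluene, 4 Å MS, 40 °C, 3 equiv 5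
Reagents that add atoms: none (5 is the numbered reactant; water is lost)
Why: Proposed new method: the confined, strongly acidic IDPi hydrogen-bonds and protonates the parent o-quinone methide formed by dehydration of 4, giving a tight chiral ion pair. The CH2 terminus of the 1,1-disubstituted alkene attacks the methide carbon, and the resulting tertiary cation is captured by the phenol OH inside the anion pocket, which discriminates Me from CH2CH2Br and sets the quaternary C2. The closest known chemistry is the chiral-phosphoric-acid [4+2] of o-quinone methides with vinyl ethers and enamides, combined with IDPi-catalysed hydroalkoxylation of unactivated alkenes. Here it is applied to a C4-unsubstituted o-quinone methide and a simple aliphatic alkene, forming the pyran ring and the stereocenter in one step.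

**Step 5**
Reactants: 7, ethyl pent-4-ynoate
Product: 8, ethyl (4E)-5-iodo-4-methylpent-4-enoate
Conditions: Me3Al, Cp2ZrCl2 (cat.), ClCH2CH2Cl, 0 °C→rt; then I2, THF, −30 °C
Reagents that add atoms: trimethylaluminium, C[Al](C)C; iodine, II
Why: Negishi Zr-catalysed syn-methylalumination places Me on the internal carbon and Al on the terminal carbon, and iodination then gives the (E)-trisubstituted vinyl iodide with I trans to the chain.

**Step 6**
Reactants: 6; 8
Product: 9, ethyl (4E)-7-[(2R)-6-(TBSO)-2,8-dimethylchroman-2-yl]-4-methylhept-4-enoate
Conditions: (a) Zn dust, LiCl, TMSCl/BrCH2CH2Br (cat.), THF, 50 °C; (b) 8, Pd(PPh3)4 (5 mol %), THF, 50 °C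
Reagents that add atoms: none
Why: A Negishi sp3–sp2 coupling of the primary alkylzinc with the vinyl iodide proceeds with retention of alkene geometry (E) and is compatible with the ester and aryl silyl ether. The quaternary stereocenter is three bonds from zinc and is not touched.

**Step 7**
Reactants: 9
Product: 10, (4E)-7-[(2R)-6-(TBSO)-2,8-dimethylchroman-2-yl]-4-methylhept-4-enal
Conditions: DIBAL-H (1.05 equiv), CH2Cl2, −78 °C
Reagents that add atoms: none
Why: Partial reduction of the aliphatic ester at −78 °C stops at the aldehyde. The trisubstituted alkene and aryl silyl ether are inert.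

**Step 8**
Reactants: 10; 11, 2-(triphenylphosphoranylidene)propanal (O=CC(C)=P(c1ccccc1)(c1ccccc1)c1ccccc1)
Product: 12, (2E,6E)-9-[(2R)-6-(TBSO)-2,8-dimethylchroman-2-yl]-2,6-dimethylnona-2,6-dienal
Conditions: 11 (1.3 equiv), toluene, 80 °C
Reagents that add atoms: none (11 is the numbered reactant)
Why: A stabilized-ylide Wittig reaction is strongly E-selective, giving the C10′=C11′ alkene required in the target.

**Step 9**
Reactants: 12; 13, allyldiisopropoxyborane (C=CCB(OC(C)C)OC(C)C)
Product: 14, (4R,5E,9E)-12-[(2R)-6-(TBSO)-2,8-dimethylchroman-2-yl]-5,9-dimethyldodeca-1,5,9-trien-4-ol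
Conditions: 3,3′-diaryl-BINOL (15 mol %; the antipode that gives the (R) carbinol), toluene, 4 Å MS, −20 °C
Reagents that add atoms: none (13 is the numbered reactant)
Why: BINOL-catalysed asymmetric allylboration (Schaus type) proceeds through a chair transition state in which the chiral diol exchanges with one isopropoxy group. The aldehyde face is selected in this transition state, which sets the (R) carbinol C12′.

**Step 10**
Reactants: 14; 15, 2-methylbut-2-ene (CC=C(C)C)
Product: 16, O-TBS sargachromanol C: (2R)-6-(TBSO)-2-[(3E,7E,9R)-9-hydroxy-4,8,12-trimethyltrideca-3,7,11-trien-1-yl]-2,8-dimethylchroman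
Conditions: Hoveyda–Grubbs II (5 mol %), 15 (20 equiv), CH2Cl2, 40 °C (sealed)
Reagents that add atoms: none (15 is the numbered reactant)
Why: Cross-metathesis of the monosubstituted alkene with excess 2-methylbut-2-ene converts =CH2 into =CMe2 (prenyl terminus). The hindered trisubstituted alkenes and the carbinol stereocenter are untouched.

**Step 11**
Reactants: 16
Product: 17, sargachromanol C
Conditions: TBAF, AcOH (1:1), THF, 0 °C, degassed
Reagents that add atoms: none
Why: Fluoride cleavage of the aryl silyl ether, buffered to avoid base-mediated side reactions and kept oxygen-free to protect the electron-rich chroman-6-ol, liberates the free phenol and gives the target.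

## Compound list

1 | 2-methylbenzene-1,4-diol | Cc1cc(O)ccc1O | starting material
2 | 4-(TBSO)-2-methylphenol | Cc1cc(O[Si](C)(C)C(C)(C)C)ccc1O | intermediate
3 | 5-(TBSO)-2-hydroxy-3-methylbenzaldehyde | Cc1cc(O[Si](C)(C)C(C)(C)C)cc(C=O)c1O | intermediate
4 | [2-hydroxy-3-methyl-5-(TBSO)phenyl]methanol | Cc1cc(O[Si](C)(C)C(C)(C)C)cc(CO)c1O | intermediate
5 | 4-bromo-2-methylbut-1-ene | C=C(C)CCBr | starting material
6 | (2S)-2-(2-bromoethyl)-6-(TBSO)-2,8-dimethylchroman | BrCC[C@]1(C)CCc2cc(O[Si](C)(C)C(C)(C)C)cc(C)c2O1 | intermediate
7 | ethyl pent-4-ynoate | CCOC(=O)CCC#C | starting material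
8 | ethyl (4E)-5-iodo-4-methylpent-4-enoate | CCOC(=O)CC/C(C)=C/I | intermediate
9 | ethyl (4E)-7-[(2R)-6-(TBSO)-2,8-dimethylchroman-2-yl]-4-methylhept-4-enoate | CCOC(=O)CC/C(C)=C/CC[C@]1(C)CCc2cc(O[Si](C)(C)C(C)(C)C)cc(C)c2O1 | intermediate
10 | (4E)-7-[(2R)-6-(TBSO)-2,8-dimethylchroman-2-yl]-4-methylhept-4-enal | O=CCC/C(C)=C/CC[C@]1(C)CCc2cc(O[Si](C)(C)C(C)(C)C)cc(C)c2O1 | intermediate
11 | 2-(triphenylphosphoranylidene)propanal | O=CC(C)=P(c1ccccc1)(c1ccccc1)c1ccccc1 | starting material
12 | (2E,6E)-9-[(2R)-6-(TBSO)-2,8-dimethylchroman-2-yl]-2,6-dimethylnona-2,6-dienal | O=C/C(C)=C/CC/C(C)=C/CC[C@]1(C)CCc2cc(O[Si](C)(C)C(C)(C)C)cc(C)c2O1 | intermediate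
13 | allyldiisopropoxyborane | C=CCB(OC(C)C)OC(C)C | starting material
14 | (4R,5E,9E)-12-[(2R)-6-(TBSO)-2,8-dimethylchroman-2-yl]-5,9-dimethyldodeca-1,5,9-trien-4-ol | C=CC[C@@H](O)/C(C)=C/CC/C(C)=C/CC[C@]1(C)CCc2cc(O[Si](C)(C)C(C)(C)C)cc(C)c2O1 | intermediate
15 | 2-methylbut-2-ene | CC=C(C)C | starting material
16 | O-TBS sargachromanol C | CC(C)=CC[C@@H](O)/C(C)=C/CC/C(C)=C/CC[C@]1(C)CCc2cc(O[Si](C)(C)C(C)(C)C)cc(C)c2O1 | intermediate
17 | sargachromanol C, (2R)-2-[(3E,7E,9R)-9-hydroxy-4,8,12-trimethyltrideca-3,7,11-trien-1-yl]-2,8-dimethylchroman-6-ol | CC(C)=CC[C@@H](O)/C(C)=C/CC/C(C)=C/CC[C@]1(C)CCc2cc(O)cc(C)c2O1 | target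

## Totals

Total steps: 11 (including the vinyl-iodide preparation, step 5). Longest linear sequence: 10 steps (1→2→3→4→6→7→8→9→10→11).

## Three steps most likely to fail

1. **Step 4 (proposed new [4+2]).** Risks are low ee from poor Me versus CH2CH2Br discrimination, oligomerisation of the parent o-quinone methide, and proton loss from the cation to give the ene-type phenol. Fallback (known chemistry, different approach): make racemic 6 with an achiral acid (TfOH or Sc(OTf)3) in the same known o-quinone methide/alkene cycloaddition, then resolve at the ester stage 9 by preparative chiral-phase HPLC/SFC.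
2. **Step 9 (catalytic asymmetric allylboration of the α-methyl enal).** Risks are moderate ee and slow conversion. Fallback: stoichiometric Brown allylation with (+)- or (−)-Ipc2B-allyl at −78 °C, which is a different reagent class and known to work for α-methyl enals.
3. **Step 10 (cross-metathesis on a polyene with a free allylic alcohol).** Risks are exchange at the internal trisubstituted alkenes and low conversion. Fallback: skip steps 9–10 and add prenylbarium (α-selective, Yamamoto type) to enal 12 to give the racemic linear prenyl carbinol. Oxidise it with Dess–Martin periodinane to the dienone, reduce it with the CBS catalyst and borane to set (R), and finish with step 11.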